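**Assumption:** the target has no stereocentre and its only non-aromatic alkene is locked cis in a ring. It is therefore achiral, "single enantiomer" means the compound itself, and no asymmetric step is needed.

## Retrosynthetic overview
1. Target ⇒ its 3,4-dihydro (chroman) analogue. The pyran alkene is installed last by DDQ dehydrogenation because it would not survive the oxidative rearrangement.
2. Ring C (4-pyranone) ⇒ acid cyclisation of a 2-aryl-3,3-dimethoxypropiophenone ⇒ oxidative 1,2-aryl shift of a chalcone.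
3. Chalcone ⇒ Claisen–Schmidt aldol condensation (key C–C bond, the future C2–C3) of MOM-protected paeonol (ring A) and 5-methoxy-2,2-dimethylchroman-6-carbaldehyde (rings B and D).
4. Aldehyde ⇒ 2,4-dihydroxybenzaldehyde by O-propargylation, aromatic Claisen/electrocyclisation, hydrogenation and O-methylation.
5. Ring order: rings A and B are bought, ring D (dimethylpyran) is formed first, ring C second, and the ring D alkene is restored last.

## Route

**Step 1**
Reactants: 1 2,4-dihydroxybenzaldehyde; 2 3-chloro-3-methylbut-1-yne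
Product: 3 2-hydroxy-4-[(2-methylbut-3-yn-2-yl)oxy]benzaldehyde
Conditions: K2CO3 (1.5 equiv), KI (10 mol %), CuI (5 mol %), DMF, 65 °C, 16 h
Reagents that add atoms: none
Why: In this copper-assisted Williamson-type O-propargylation the 4-OH is the more acidic, unchelated phenol while the 2-OH is hydrogen-bonded to the aldehyde, so only O4 is alkylated and no stereocentre forms.

**Step 2**
Reactants: 3 2-hydroxy-4-[(2-methylbut-3-yn-2-yl)oxy]benzaldehyde
Product: 6 chromene aldehyde (5-hydroxy-2,2-dimethyl-2H-chromene-6-carbaldehyde), via allenylphenol 4 (not isolated), via ortho-quinone methide 5 (not isolated)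
Conditions: PhNEt2, 190 °C, 3 h, N2
Reagents that add atoms: none
Why: In this aromatic propargyl Claisen cascade the [3,3]-shift goes to C3 because the chelated ortho-hydroxyaldehyde gives C3–C4 more double-bond character, and a 1,5-H shift followed by oxa-6π electrocyclisation then closes ring D without creating a stereocentre.

**Step 3**
Reactants: 6 5-hydroxy-2,2-dimethyl-2H-chromene-6-carbaldehyde
Product: 7 5-hydroxy-2,2-dimethylchroman-6-carbaldehyde
Conditions: H2 (1 atm), 10% Pd/C, EtOAc, rt, stopped after 1 equiv H2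
Reagents that add atoms: none
Why: Heterogeneous catalytic hydrogenation saturates the cis-styrenyl alkene much faster than it reduces the chelated, electron-rich aryl aldehyde, which masks the alkene that trivalent thallium would otherwise attack in step 7.

**Step 4**
Reactants: 7 5-hydroxy-2,2-dimethylchroman-6-carbaldehyde
Product: 8 5-methoxy-2,2-dimethylchroman-6-carbaldehyde
Conditions: MeI, K2CO3, DMF, rt to 40 °C
Reagents that add atoms: iodomethane (MeI), CI
Why: This Williamson ether synthesis in a dipolar aprotic solvent breaks the chelate and methylates the only acidic site, and the aldehyde cannot enolise.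

**Step 5**
Reactants: 9 paeonol (1-(2-hydroxy-4-methoxyphenyl)ethanone)
Product: 11 1-[4-methoxy-2-(methoxymethoxy)phenyl]ethanone, via sodium phenoxide 10 (not isolated)
Conditions: NaH (1.1 equiv), DMF, 0 °C; then MOMCl, 0 °C to rt
Reagents that add atoms: chloromethyl methyl ether (MOMCl), COCCl
Why: In this Williamson-type acetal protection NaH irreversibly deprotonates the chelated phenol well ahead of the ketone α-CH, and the MOM ether later blocks flavanone and aurone formation.

**Step 6**
Reactants: 11 1-[4-methoxy-2-(methoxymethoxy)phenyl]ethanone; 8 5-methoxy-2,2-dimethylchroman-6-carbaldehyde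
Product: 13 chalcone ((E)-1-[4-methoxy-2-(methoxymethoxy)phenyl]-3-(5-methoxy-2,2-dimethylchroman-6-yl)prop-2-en-1-one), via aldol adduct 12 (not isolated)
Conditions: KOH, EtOH–H2O, rt, 36 h
Reagents that add atoms: none
Why: In this Claisen–Schmidt crossed aldol condensation only the ketone can form an enolate and only the aldehyde is a good acceptor, and E1cB dehydration erases the carbinol centre of 12 to give the thermodynamically favoured E-enone.

**Step 7**
Reactants: 13 chalcone
Product: 15 acetal (racemic 1-[4-methoxy-2-(methoxymethoxy)phenyl]-3,3-dimethoxy-2-(5-methoxy-2,2-dimethylchroman-6-yl)propan-1-one), via methoxythallation adduct 14 (not isolated)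
Conditions: Tl(NO3)3·3H2O (1.1 equiv), MeOH–CH2Cl2 (4:1), rt, 4 h; aq. NaHCO3 work-up
Reagents that add atoms: methanol (two molecules), CO
Why: In this thallium trinitrate oxidative 1,2-aryl rearrangement, methoxythallation places OMe on the donor-stabilised β-carbon and reductive loss of monovalent thallium drives migration of the strongly donating 2,4-dialkoxyaryl group, giving a racemic centre that is erased in step 8.

**Step 8**
Reactants: 15 acetal
Product: 18 7-methoxy-3-(5-methoxy-2,2-dimethylchroman-6-yl)-4H-chromen-4-one, via free-phenol acetal 16 (not isolated), via 2-methoxyisoflavanone 17 (not isolated)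
Conditions: HCl (1.25 M in MeOH), reflux, 3 h
Reagents that add atoms: none
Why: Acid-catalysed acetal exchange removes the MOM group, the freed phenol closes ring C by intramolecular transacetalisation, and β-elimination of methanol gives the conjugated 4-pyranone and removes the remaining stereocentres.

**Step 9**
Reactants: 18 7-methoxy-3-(5-methoxy-2,2-dimethylchroman-6-yl)-4H-chromen-4-one
Product: 19 7-methoxy-3-(5-methoxy-2,2-dimethyl-2H-chromen-6-yl)-4H-chromen-4-one (target)
Conditions: DDQ (1.5 equiv), dry 1,4-dioxane, reflux, 12 h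
Reagents that add atoms: none
Why: In this DDQ dehydrogenation hydride is abstracted from the benzylic C4–H of ring D, whose cation is stabilised by two ortho oxygen substituents, and loss of a C3 proton gives the ring-locked cis alkene with no stereocentre involved.

## Compound list
1 | 2,4-dihydroxybenzaldehyde | O=Cc1ccc(O)cc1O | starting material
2 | 3-chloro-3-methylbut-1-yne | C#CC(C)(C)Cl | starting material
3 | 2-hydroxy-4-[(2-methylbut-3-yn-2-yl)oxy]benzaldehyde | O=Cc1ccc(OC(C)(C)C#C)cc1O | intermediate
4 | 2,4-dihydroxy-3-(3-methylbuta-1,2-dien-1-yl)benzaldehyde (allenylphenol, not isolated) | O=Cc1ccc(O)c(C=C=C(C)C)c1O | intermediate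
5 | 2-hydroxy-3-(3-methylbut-2-en-1-ylidene)-4-oxocyclohexa-1,5-diene-1-carbaldehyde (ortho-quinone methide, not isolated) | O=CC1=C(O)C(=CC=C(C)C)C(=O)C=C1 | intermediate
6 | 5-hydroxy-2,2-dimethyl-2H-chromene-6-carbaldehyde | O=Cc1ccc2OC(C)(C)C=Cc2c1O | intermediate
7 | 5-hydroxy-2,2-dimethylchroman-6-carbaldehyde | O=Cc1ccc2OC(C)(C)CCc2c1O | intermediate
8 | 5-methoxy-2,2-dimethylchroman-6-carbaldehyde | O=Cc1ccc2OC(C)(C)CCc2c1OC | intermediate
9 | paeonol, 1-(2-hydroxy-4-methoxyphenyl)ethanone | CC(=O)c1ccc(OC)cc1O | starting material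
10 | sodium 2-acetyl-5-methoxyphenoxide (not isolated) | CC(=O)c1ccc(OC)cc1[O-].[Na+] | intermediate
11 | 1-[4-methoxy-2-(methoxymethoxy)phenyl]ethanone | CC(=O)c1ccc(OC)cc1OCOC | intermediate
12 | racemic 3-hydroxy-1-[4-methoxy-2-(methoxymethoxy)phenyl]-3-(5-methoxy-2,2-dimethylchroman-6-yl)propan-1-one (aldol adduct, not isolated) | COCOc1cc(OC)ccc1C(=O)CC(O)c1ccc2OC(C)(C)CCc2c1OC | intermediate
13 | (E)-1-[4-methoxy-2-(methoxymethoxy)phenyl]-3-(5-methoxy-2,2-dimethylchroman-6-yl)prop-2-en-1-one | COCOc1cc(OC)ccc1C(=O)/C=C/c1ccc2OC(C)(C)CCc2c1OC | intermediate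
14 | 2-(dinitratothallio)-3-methoxy-1-[4-methoxy-2-(methoxymethoxy)phenyl]-3-(5-methoxy-2,2-dimethylchroman-6-yl)propan-1-one (methoxythallation adduct, not isolated) | COCOc1cc(OC)ccc1C(=O)C([Tl](O[N+](=O)[O-])O[N+](=O)[O-])C(OC)c1ccc2OC(C)(C)CCc2c1OC | intermediate
15 | racemic 1-[4-methoxy-2-(methoxymethoxy)phenyl]-3,3-dimethoxy-2-(5-methoxy-2,2-dimethylchroman-6-yl)propan-1-one | COCOc1cc(OC)ccc1C(=O)C(C(OC)OC)c1ccc2OC(C)(C)CCc2c1OC | intermediate
16 | racemic 1-(2-hydroxy-4-methoxyphenyl)-3,3-dimethoxy-2-(5-methoxy-2,2-dimethylchroman-6-yl)propan-1-one (not isolated) | COc1ccc(C(=O)C(C(OC)OC)c2ccc3OC(C)(C)CCc3c2OC)c(O)c1 | intermediate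
17 | 2,7-dimethoxy-3-(5-methoxy-2,2-dimethylchroman-6-yl)chroman-4-one (diastereomer mixture, not isolated) | COC1Oc2cc(OC)ccc2C(=O)C1c1ccc2OC(C)(C)CCc2c1OC | intermediate
18 | 7-methoxy-3-(5-methoxy-2,2-dimethylchroman-6-yl)-4H-chromen-4-one | COc1ccc2c(=O)c(-c3ccc4OC(C)(C)CCc4c3OC)coc2c1 | intermediate
19 | 7-methoxy-3-(5-methoxy-2,2-dimethyl-2H-chromen-6-yl)-4H-chromen-4-one | COc1ccc2c(=O)c(-c3ccc4c(c3OC)C=CC(C)(C)O4)coc2c1 | target

## Summary
Total step count: 9.
Longest linear sequence: 8 steps (1 → 3 → 6 → 7 → 8 → 13 → 15 → 18 → 19). Step 5 lies on the short side branch.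

**The three steps most likely to fail**

**Step 9 (DDQ dehydrogenation).** It may stall or over-oxidise. The fallback never removes the alkene and replaces the electrophilic oxidant with chemistry that an electron-rich alkene tolerates. It sets out from 6, using 11 from step 5, and comes back at 19.
- Compound 6 is methylated (MeI, K2CO3, DMF) to 5-methoxy-2,2-dimethyl-2H-chromene-6-carbaldehyde F4.
- Claisen–Schmidt condensation of this aldehyde and 11 (KOH, EtOH) gives the chromene chalcone (E)-1-[4-methoxy-2-(methoxymethoxy)phenyl]-3-(5-methoxy-2,2-dimethyl-2H-chromen-6-yl)prop-2-en-1-one F5.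
- Nucleophilic Weitz–Scheffer epoxidation (H2O2, NaOH, MeOH–THF, 0 °C) attacks only the electron-poor enone. It gives the racemic trans-epoxide [4-methoxy-2-(methoxymethoxy)phenyl][3-(5-methoxy-2,2-dimethyl-2H-chromen-6-yl)oxiran-2-yl]methanone F6.
- BF3·OEt2 (CH2Cl2, −20 °C) opens the epoxide at the benzylic carbon and triggers a 1,2-acyl shift. The product is the formyl ketone 3-[4-methoxy-2-(methoxymethoxy)phenyl]-2-(5-methoxy-2,2-dimethyl-2H-chromen-6-yl)-3-oxopropanal F7.
- Methanolic HCl then removes the MOM group and cyclodehydrates directly to 19.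

**Step 7 (thallium-mediated aryl shift).** The electron-rich ring B may be over-oxidised, or conversion may be incomplete. The fallback closes the oxygen ring first and migrates the aryl group on a flavanone. It sets out from 13 and comes back at 18.
- Mild methanolic HCl (rt) cleaves the MOM ether to the 2'-hydroxychalcone (E)-1-(2-hydroxy-4-methoxyphenyl)-3-(5-methoxy-2,2-dimethylchroman-6-yl)prop-2-en-1-one F2.
- Intramolecular oxa-Michael addition (NaOAc, EtOH, reflux) gives the racemic flavanone 7-methoxy-2-(5-methoxy-2,2-dimethylchroman-6-yl)chroman-4-one F3.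
- The trivalent iodine reagent PhI(OH)OTs (MeCN, reflux) induces a 2→3 aryl shift with loss of a proton, giving 18 and replacing steps 7 and 8.

**Step 1 (O-alkylation by a hindered tertiary propargylic chloride).** It may be sluggish, or the chloride may eliminate. The fallback avoids the propargyl ether altogether. It sets out from 1 and comes back at 6.
- Compound 1 is condensed with 3-methylbut-2-enal (Ca(OH)2, MeOH, rt).
- The phenoxide adds through C3 to the enal to give the carbinol 2,4-dihydroxy-3-(1-hydroxy-3-methylbut-2-en-1-yl)benzaldehyde F1.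
- This carbinol loses water to the same ortho-quinone methide 5, which electrocyclises to 6, replacing steps 1 and 2.

## Further compounds
F1 | step 1 | racemic 2,4-dihydroxy-3-(1-hydroxy-3-methylbut-2-en-1-yl)benzaldehyde | O=Cc1ccc(O)c(C(O)C=C(C)C)c1O
F2 | step 7 | (E)-1-(2-hydroxy-4-methoxyphenyl)-3-(5-methoxy-2,2-dimethylchroman-6-yl)prop-2-en-1-one | COc1ccc(C(=O)/C=C/c2ccc3OC(C)(C)CCc3c2OC)c(O)c1
F3 | step 7 | racemic 7-methoxy-2-(5-methoxy-2,2-dimethylchroman-6-yl)chroman-4-one | COc1ccc2C(=O)CC(c3ccc4OC(C)(C)CCc4c3OC)Oc2c1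
F4 | step 9 | 5-methoxy-2,2-dimethyl-2H-chromene-6-carbaldehyde | O=Cc1ccc2OC(C)(C)C=Cc2c1OC
F5 | step 9 | (E)-1-[4-methoxy-2-(methoxymethoxy)phenyl]-3-(5-methoxy-2,2-dimethyl-2H-chromen-6-yl)prop-2-en-1-one | COCOc1cc(OC)ccc1C(=O)/C=C/c1ccc2OC(C)(C)C=Cc2c1OC
F6 | step 9 | racemic trans-[4-methoxy-2-(methoxymethoxy)phenyl][3-(5-methoxy-2,2-dimethyl-2H-chromen-6-yl)oxiran-2-yl]methanone (one enantiomer drawn) | COCOc1cc(OC)ccc1C(=O)[C@@H]1O[C@H]1c1ccc2OC(C)(C)C=Cc2c1OC
F7 | step 9 | racemic 3-[4-methoxy-2-(methoxymethoxy)phenyl]-2-(5-methoxy-2,2-dimethyl-2H-chromen-6-yl)-3-oxopropanal | COCOc1cc(OC)ccc1C(=O)C(C=O)c1ccc2OC(C)(C)C=Cc2c1OC
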